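One reagent goes per substrate converted: the winter run stands at 55.0 % product, and its charges stand at 55.0 %.

common to all: substrate 0.40 M; added ligand 2.7 mM

| run | reagent | free catalyst | remark |
|---|---|---|---|
| winter | 0.22 M | 1.4 mM | run made earlier |
| spring | 0.33 M | 1.4 mM | run made earlier |
| autumn | 0.44 M | 2.1 mM | run made earlier |
| flask | 0.440 M | 1.4 mM |  |

| run | time / h | product / % | substrate / % |
|---|---|---|---|
| winter | 2.00 | 55.0 | 45.1 |
| winter | 4.00 | 54.9 | 44.8 |
| winter | 6.00 | 55.1 | 45.2 |
| winter | 8.00 | 54.8 | 44.8 |
| winter | 10.0 | 54.8 | 45.2 |
| spring | 2.00 | 82.6 | 17.0 |
| spring | 4.00 | 82.7 | 17.4 |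
| spring | 6.00 | 83.0 | 17.7 |
| spring | 8.00 | 82.5 | 17.4 |
| spring | 10.0 | 82.2 | 17.7 |
| autumn | 0.833 | 99.8 | 0 |
| autumn | 2.50 | 100.3 | 0.5 |
| autumn | 4.00 | 100.2 | 0.2 |
| autumn | 6.00 | 99.3 | 0 |
| autumn | 10.0 | 99.9 | 0 |

(standard deviation of a reading: 0.3 percentage points)

- reactions considered so far: reagent + free catalyst -> catalyst intermediate A; substrate + catalyst intermediate A -> catalyst intermediate B; catalyst intermediate B <-> catalyst intermediate C; catalyst intermediate C <-> released group + catalyst intermediate D; catalyst intermediate D -> free catalyst + product; free catalyst + added ligand <-> idle complex

- apparent order in free catalyst when 30 % of the substrate are converted (percent change of the rate of making product for one percent more free catalyst charged)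
- apparent order in reagent when 30 % of the substrate are converted (percent change of the rate of making product for one percent more reagent charged)

Which charge gives out first in the flask? Reagent is charged at 1.10 times the substrate, more than one to one, so substrate is the limiting reagent.

What is present at the moment asked about? At 30 % conversion the flask holds 0.320 M of reagent, less at most 1.4 mM held on the catalyst. This is the reagent margin, the reagent charged less the substrate converted.

What does one percent more reagent charged do to it? The amount converted stays the same at that conversion, so the relative rise of [reagent] in the flask is 1.38 times the relative rise of the charge. If the order in reagent present lies between zero and one, our reckoning puts the order in reagent charged between zero and 1.38. The autumn run already reads 99.8 % product at 0.833 h, so it shows no rate at that conversion, and we leave the order inside that range.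

The forecast gives 1.3 for free catalyst (range 0.9 to 2.1) and 0.7 for reagent (range 0 to 1.4), with the words “If free or idle catalyst is the resting state, ord_B is about 1.4; if intermediate A or later rests, about 0.”

The flask gives 1.1 in free catalyst and 0.25 in reagent, so the forecast for reagent stands higher.

    reagent + free catalyst → catalyst intermediate A (k = 10.0 M⁻¹ s⁻¹)
    substrate + catalyst intermediate A → catalyst intermediate B (k = 62.0 M⁻¹ s⁻¹)
    catalyst intermediate B ⇌ catalyst intermediate C (K = 0.720, k = 1.00 s⁻¹)
    catalyst intermediate C ⇌ released group + catalyst intermediate D (K = 13.0 M, k = 2.70 s⁻¹)
    catalyst intermediate D → free catalyst + product (k = 8.80 s⁻¹)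
    free catalyst + added ligand ⇌ idle complex (K = 6400 M⁻¹, k = 1.00 M⁻¹ s⁻¹)

When 30 % of the substrate are converted in the flask, free catalyst is 12.4 % of the catalyst charged. Divided by the factor 1.38 from the margin, the order in reagent charged gives 0.185 as the order in reagent present, by our reckoning. In the spring run the margin reaches zero at 82.5 % conversion, and its product reads 82.6 % at 2.00 h.

(The earlier runs and the new flask are simulated for substances that don't exist, noise included.)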